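# Design of a synthesis of (2R,3R)-7-O-geranylfustin (16)

Abbreviations in names: geranyl = (2E)-3,7-dimethylocta-2,6-dien-1-yl; TBS = tert-butyldimethylsilyl.

## The problem

Compound 16 is a (2R,3R)-2,3-trans-dihydroflavonol. Benzene ring A is fused through C4a and C8a to the pyranone ring C, with O1 on C8a and the C4 carbonyl on C4a; the catechol ring B hangs from C2, a hydroxyl from C3, and O7 (para to C4a) carries a geranyl chain. The only stereocentres are C2 and C3, and they are not independent: once C2 is fixed, a group entering C3 comes in anti to ring B, and the diequatorial trans isomer is also the more stable one, so absolute control is needed at C2 alone. Both centres are fragile. C2 is benzylic and β to the ketone with the O1 phenoxide as leaving group, so base opens ring C towards a 2'-hydroxychalcone and racemises it; C3 is an enolisable α-ketol carbon that can epimerise or be dehydrogenated to the flavonol. The geranyl ether rules out hydrogenation, peracids, halonium reagents and strong acids (allyl cation formation), and it should not be left with electron-rich zerovalent palladium for long. The catechol must stay masked to the end by groups that come off without base, hydrogen or strong acid, which points to silyl ethers. The feature that allows a short synthesis is that O1 and the C4 carbonyl sit on adjacent carbons of ring A, while C2–C3 is a two-carbon unit bearing only ring B: an ortho-iodophenol, carbon monoxide and an arylacetylene together hold every atom of rings A, B and C, and the planar flavone they give has no stereocentre to lose.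

## Retrosynthesis

**16 to 15.** The last step should be a deprotection and nothing else. Cutting the two O–Si bonds of ring B leads to the bis-silyl ether 15. Benzyl ethers (hydrogenolysis), acetal-type ethers (strong acid) and esters (base) would each collide with the geranyl ether or with the base-labile C2/C3 pair, whereas aryl silyl ethers fall to buffered fluoride near neutrality. The forward step only has to cleave two aryl O–Si bonds and leave the rest alone.

**15 to 13.** The C3–O bond is cut next, giving the (2S)-flavanone 13; the descriptor at C2 changes with the loss of the C3 oxygen, the spatial arrangement does not. Carrying the C3 oxygen from an earlier, unsaturated stage would leave no reliable reduction that sets C2 and C3 together. Oxidising the enolate instead lets C2 dictate C3. The oxidant must be an oxygen electrophile that ignores trisubstituted alkenes, which excludes peracids and points to an N-sulfonyloxaziridine acting on the sodium enolate 14. The enolate must be formed and consumed cold so that β-elimination of the O1 phenoxide does not open ring C. One stereocentre and one heteroatom are removed by this cut.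

**13 to 12.** Removing the hydrogen at C2 (and one at C3) takes 13 back to the flavone 12, which has no stereocentre and tolerates heat and base. Hydrogenation catalysts would threaten the two alkenes of the geranyl chain, whereas a copper hydride generated from a silane reduces only the conjugated enone. Other ways of setting C2, such as aryl addition to a chromone or oxa-Michael closure of a chalcone, belong to different ring constructions. The forward step needs face selectivity at a β-carbon that carries an aryl and an aryloxy group, must stop at the ketone, and must stay non-basic.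

**12 to 5, 8 and 9.** Ring C is taken apart at three bonds at once: C4a–C4, C4–C3 and O1–C2. This gives the iodophenol 5, the arylacetylene 8 and carbon monoxide 9, by way of the ortho-hydroxyaryl ynone 10 and the enaminone 11, neither of which is isolated. Chalcone or diketone routes to the same flavone need an acetophenone, an aroyl donor, strong base and a separate oxidation or dehydration. A CO-free coupling of 5 with 8 would close a five-membered ring. Here C4 arrives at the right oxidation level from 9, and the fragments are two stereocentre-free aromatics of similar size. The forward reaction needs CO insertion to beat direct alkynylation, six-membered closure to beat five-membered closure, and tolerance of the allylic ether and the silyl ethers.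

**5 to 1 and 2.** The C–I bond of 5 is cut to give the phenol 4, whose hydroxyl comes from the benzoate 3, made from resorcinol monobenzoate 1 and geranyl bromide 2. Starting from 1 differentiates the two resorcinol oxygens before any alkylation. Introducing iodine before the oxygens are differentiated would leave two hydroxyls of similar reactivity, the more acidic being the wrong one. Iodination is placed last and on the phenoxide, because phenoxide iodination is compatible with the alkenes. It must go ortho to the hydroxyl and para to the ether oxygen.

**8 to 6.** The alkyne carbon is removed from 8 to give the aldehyde 7, and the two silyl groups are removed to give 3,4-dihydroxybenzaldehyde 6. A one-carbon homologation that runs without alkoxide in a protic solvent is needed, because aryl silyl ethers do not survive carbonate in methanol. The Colvin rearrangement does this in one step, against two for a dibromoolefination–elimination sequence.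

## Roads not taken

**Alternative 1:** The cut is made at the two bonds joining ring C to ring A, O1–C8a and C4–C4a. Ring A enters as an aryne and the O1–C2–C3–C4 chain as an acyclic β-hydroxy ester with both stereocentres in place. The product of the key step would be the chromanone A1, (2R,3R)-3,7-bis(benzyloxy)-5-bromo-2-[3,4-bis(TBS-oxy)phenyl]chroman-4-one. In the forward direction CsF would turn the silyl triflate A2 into its aryne. The benzylic alkoxide of the hydroxy ester A3 would add to the aryne carbon remote from bromine, and the aryl anion left at C4a, next to bromine, would attack the methyl ester.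

- Merits: the route is convergent, C2 and C3 come from acyclic chemistry, and ring C is never exposed as a flavanone enolate.
- Weak points:
  - The bromine that steers the addition is not part of 16. Its clean removal by hydrogenolysis, which would also take off both benzyl groups, is impossible once the geranyl chain is present. O7 would therefore travel as a benzyl ether and be geranylated late, beside the free C3 hydroxyl, on a base-sensitive dihydroflavonol.
  - The alkoxide of A3 is that of an aldol-type adduct and can suffer retro-aldol cleavage or α-epimerisation under fluoride before the aryne captures it.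
  - The anti relationship needed in A3 is not the one delivered by syn-dihydroxylation of an E-cinnamate.
  - A2 needs several steps of its own.
- Comparison: this road is better in that the configuration is settled before ring C exists and no strong base meets ring C. The chosen plan sets against this a key step in which every atom ends in the target, a geranyl group carried from the first step, and a clearly shorter sequence.

**Alternative 2:** Only C3–C4 is cut. Ring C would be closed by an intramolecular crossed benzoin reaction of the dialdehyde A5, 2-[3,4-bis(TBS-oxy)phenyl]-2-[2-formyl-5-(geranyloxy)phenoxy]acetaldehyde. A chiral aminoindanol-derived triazolium salt with i-Pr2NEt would turn the aromatic aldehyde into a Breslow intermediate that attacks the aliphatic aldehyde, while the C2 centre of A5, α to that aldehyde, equilibrates. The product A4 is identical in structure with 15.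

- Merits: both stereocentres and the α-ketol arise in one catalytic step, and a single deprotection would remain.
- Weak points:
  - The carbene must choose the aromatic aldehyde as acyl anion donor although the aliphatic one is more electrophilic and less hindered; the wrong choice gives the isomeric 4-hydroxychroman-3-one or dimers.
  - Precedent for aldehyde–aldehyde ring closures of this kind is much thinner than for aldehyde–ketone cases.
  - One catalyst must control the absolute configuration, the trans relationship and a dynamic resolution together.
  - The product carries the same base-labile C2 and C3 centres and stays in the amine–carbene medium in which they can epimerise.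
  - A5 is an α-aryl-α-aryloxy acetaldehyde that is hard to make and to store, and it needs two aldehydes at different oxidation-state histories on one molecule.
- Comparison: in steps after the key step this road is better, and it needs neither an asymmetric reduction nor a flavanone enolate. The chosen plan sets against this a key step of established type on robust, stereocentre-free partners, and two stereocentres set one at a time by reactions whose selectivity can each be checked and corrected.

**Alternative 3:** C3–C4 and O1–C2 are cut as a [4+2] cycloaddition. A chiral BINOL-derived phosphoric acid would dehydrate the 2-hydroxybenzyl alcohol A7, 5-(geranyloxy)-2-(hydroxymethyl)phenol, to its ortho-quinone methide. This would take up the E-enol ester A8, (E)-2-[3,4-bis(TBS-oxy)phenyl]ethenyl acetate, to give the 2,3-trans flavan-3-yl acetate A6.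

- Merits: the precursors are simple, the union is convergent, and the E geometry is translated directly into the trans relationship with catalytic control of absolute configuration.
- Weak points:
  - A6 is at the flavan oxidation level. C4 is a methylene, and no benzylic oxidation is known that would pick C4 out beside the allylic positions and the doubly activated O–CH2 of the geranyl ether and the benzylic C2–H next to electron-rich ring B.
  - The acyloxy group polarises the enol ester so that its oxygen-bearing carbon would normally bond to O1. The required orientation relies on the electron-rich aryl group winning this contest.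
  - The acid-generated quinone methide and the acid catalyst are poor company for an allylic aryl ether with nucleophilic alkenes.
  - The acetate must later be removed under base beside silyl ethers.
- Comparison: this road is better in convergence and in setting both centres in one step. The chosen plan sets against this that C4 arrives as a carbonyl from carbon monoxide, so no late oxidation is needed.

Key step: step 6

Assumption: in step 7, (S)-DTBM-SEGPHOS stands for whichever antipode of the ligand delivers hydride to the face of C2 that gives the (2S)-flavanone; if the sense of induction is the opposite one, the (R)-ligand is used.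

## Route

Step 1
Reactants: 1 resorcinol monobenzoate (3-hydroxyphenyl benzoate); 2 geranyl bromide ((2E)-1-bromo-3,7-dimethylocta-2,6-diene)
Product: 3 3-(geranyloxy)phenyl benzoate
Conditions: K2CO3, acetone, reflux
Reagents that add atoms: none
Why: Williamson ether synthesis (SN2 of the phenoxide on the primary allylic bromide); the benzoate blocks the second resorcinol oxygen so only mono-O-alkylation is possible, and K2CO3 in acetone favours O- over C-alkylation and leaves the aryl ester intact.

Step 2
Reactants: 3 3-(geranyloxy)phenyl benzoate
Product: 4 3-(geranyloxy)phenol
Conditions: K2CO3 (0.5 equiv), MeOH, rt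
Reagents that add atoms: none
Why: Base-catalysed transesterification (methanolysis) of an aryl benzoate; the phenoxide is a good leaving group, so the ester exchanges at room temperature while the allyl aryl ether is inert to methoxide.

Step 3
Reactants: 4 3-(geranyloxy)phenol
Product: 5 5-(geranyloxy)-2-iodophenol
Conditions: I2 (1.0 equiv), NaHCO3, THF/H2O, 0 °C
Reagents that add atoms: iodine, II
Why: Electrophilic aromatic iodination of the phenoxide; the carbon ortho to the hydroxyl and para to the geranyloxy group is activated by both oxygens and less hindered than the position between them or the one flanked by the ether chain, which is the usual orientation for 3-alkoxyphenols under these conditions. Phenoxide iodination is far faster than any reaction of I2 with isolated trisubstituted alkenes, so one equivalent at 0 °C should spare the geranyl chain.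

Step 4
Reactants: 6 3,4-dihydroxybenzaldehyde
Product: 7 3,4-bis(tert-butyldimethylsilyloxy)benzaldehyde
Conditions: TBSCl (2.4 equiv), imidazole, DMF, rt
Reagents that add atoms: tert-butyldimethylsilyl chloride, CC(C)(C)[Si](C)(C)Cl
Why: Silylation of both phenols through the N-silylimidazolium donor; the aldehyde is untouched.

Step 5
Reactants: 7 3,4-bis(tert-butyldimethylsilyloxy)benzaldehyde
Product: 8 4-ethynyl-1,2-bis(tert-butyldimethylsilyloxy)benzene
Conditions: Me3SiCHN2, LiN(i-Pr)2, THF, –78 °C to rt; then H2O
Reagents that add atoms: (trimethylsilyl)diazomethane, C[Si](C)(C)C=[N+]=[N-]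
Why: Colvin rearrangement: lithiated trimethylsilyldiazomethane adds to the aldehyde, Peterson-type loss of Me3SiOLi gives a diazoalkene, and loss of N2 with a 1,2-hydrogen shift of the alkylidene carbene gives the terminal alkyne in one operation. The aprotic conditions are chosen because aryl silyl ethers would not survive carbonate in methanol.

Step 6
Reactants: 5 5-(geranyloxy)-2-iodophenol; 8 4-ethynyl-1,2-bis(tert-butyldimethylsilyloxy)benzene; 9 carbon monoxide
Product: 12 2-[3,4-bis(tert-butyldimethylsilyloxy)phenyl]-7-(geranyloxy)-4H-chromen-4-one, via ortho-hydroxyaryl ynone 10 (not isolated), via diethylamino enone 11 (not isolated)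
Conditions: PdCl2(PPh3)2 (5 mol %), CO (1–5 bar), Et2NH (solvent), 40–60 °C
Reagents that add atoms: none
Why: This is the palladium-catalysed carbonylative alkynylation–cyclisation of an ortho-iodophenol with a terminal alkyne in a secondary amine, the known carbonylative Sonogashira-type flavone synthesis. Zerovalent palladium, formed from PdCl2(PPh3)2 by the amine and the alkyne, adds oxidatively to the C–I bond of 5; CO inserts to give the aroyl complex of divalent palladium (C4a–C4), and amine-assisted transfer of the acetylide of 8 followed by reductive elimination gives ynone 10 (C4–C3). Et2NH then adds to the ynone to give the push–pull enaminone 11, whose ortho-hydroxyl attacks the amine-bearing carbon and expels Et2NH, forming O1–C2 and closing ring C by a 6-endo-trig addition–elimination. No stereocentre is created. CO insertion must outrun direct alkynylation, which is favoured by the electron-rich aryl–palladium bond, the absence of a copper cocatalyst and the CO pressure. Six-membered closure must beat five-membered closure to an aurone, which the amine secures because in 11 only C2 is electrophilic. Oxidative addition at C–I must beat ionisation of the geranyl ether, which rests on the much higher reactivity of an aryl iodide and the poor binding of a trisubstituted allyl ether to CO-ligated palladium. The moderate temperature and the absence of alkoxide or hydroxide should keep the aryl silyl ethers in place.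

Step 7
Reactants: 12 2-[3,4-bis(tert-butyldimethylsilyloxy)phenyl]-7-(geranyloxy)-4H-chromen-4-one
Product: 13 (2S)-2-[3,4-bis(tert-butyldimethylsilyloxy)phenyl]-7-(geranyloxy)chroman-4-one
Conditions: Cu(OAc)2·H2O (5 mol %), (S)-DTBM-SEGPHOS (5.5 mol %), (EtO)2MeSiH (2 equiv), t-BuOH (2 equiv), toluene, 0 °C to rt
Reagents that add atoms: none
Why: Copper hydride-catalysed asymmetric conjugate reduction of a β,β-disubstituted enone, a reaction type established for chromones: the bisphosphine-ligated CuH formed from Cu(OAc)2 and the silane adds hydride to C2 from the face selected by the ligand, which sets C2 as (2S). t-BuOH protonates the copper enolate, so the catalyst turns over, the ketone forms directly and no strong base is present to racemise 13 by ring opening; isolated alkenes and aryl silyl ethers are inert to CuH.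

Step 8
Reactants: 13 (2S)-2-[3,4-bis(tert-butyldimethylsilyloxy)phenyl]-7-(geranyloxy)chroman-4-one
Product: 15 (2R,3R)-2-[3,4-bis(tert-butyldimethylsilyloxy)phenyl]-7-(geranyloxy)-3-hydroxychroman-4-one, via sodium enolate 14 (not isolated)
Conditions: NaN(SiMe3)2 (1.1 equiv), THF, –78 °C; 2-(phenylsulfonyl)-3-phenyloxaziridine (1.3 equiv), –78 °C; AcOH quench at –78 °C
Reagents that add atoms: 2-(phenylsulfonyl)-3-phenyloxaziridine, O=S(=O)(c1ccccc1)N1OC1c1ccccc1
Why: Enolate hydroxylation with an N-sulfonyloxaziridine (Davis oxidation): C3 is the only enolisable position, the sodium enolate 14 attacks the oxaziridine oxygen and the adduct collapses to the alkoxide and the sulfonimine. The reagent approaches C3 anti to the C2 aryl group, so the new hydroxyl is trans to ring B (3R), which is also the more stable diequatorial isomer. The low temperature and the cold acid quench are meant to prevent E1cB opening of ring C, and the oxaziridine does not epoxidise the geranyl alkenes.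

Step 9
Reactants: 15 (2R,3R)-2-[3,4-bis(tert-butyldimethylsilyloxy)phenyl]-7-(geranyloxy)-3-hydroxychroman-4-one
Product: 16 (2R,3R)-2-(3,4-dihydroxyphenyl)-7-(geranyloxy)-3-hydroxychroman-4-one
Conditions: HF·pyridine, pyridine, THF, 0 °C
Reagents that add atoms: none
Why: Fluoride-mediated cleavage of aryl silyl ethers, driven by the Si–F bond; HF·pyridine buffered with pyridine is acidic enough to protect the base-labile C2 and C3 centres yet too weak to ionise the allylic aryl ether or add to the alkenes at 0 °C.

## Compound list

1 | resorcinol monobenzoate (3-hydroxyphenyl benzoate) | O=C(Oc1cccc(O)c1)c1ccccc1 | starting material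
2 | geranyl bromide ((2E)-1-bromo-3,7-dimethylocta-2,6-diene) | CC(C)=CCC/C(C)=C/CBr | starting material
3 | 3-(geranyloxy)phenyl benzoate | CC(C)=CCC/C(C)=C/COc1cccc(OC(=O)c2ccccc2)c1 | intermediate
4 | 3-(geranyloxy)phenol | CC(C)=CCC/C(C)=C/COc1cccc(O)c1 | intermediate
5 | 5-(geranyloxy)-2-iodophenol | CC(C)=CCC/C(C)=C/COc1ccc(I)c(O)c1 | intermediate
6 | 3,4-dihydroxybenzaldehyde | O=Cc1ccc(O)c(O)c1 | starting material
7 | 3,4-bis(tert-butyldimethylsilyloxy)benzaldehyde | O=Cc1ccc(O[Si](C)(C)C(C)(C)C)c(O[Si](C)(C)C(C)(C)C)c1 | intermediate
8 | 4-ethynyl-1,2-bis(tert-butyldimethylsilyloxy)benzene | C#Cc1ccc(O[Si](C)(C)C(C)(C)C)c(O[Si](C)(C)C(C)(C)C)c1 | intermediate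
9 | carbon monoxide | [C-]#[O+] | starting material
10 | 1-[4-(geranyloxy)-2-hydroxyphenyl]-3-[3,4-bis(tert-butyldimethylsilyloxy)phenyl]prop-2-yn-1-one | CC(C)=CCC/C(C)=C/COc1ccc(C(=O)C#Cc2ccc(O[Si](C)(C)C(C)(C)C)c(O[Si](C)(C)C(C)(C)C)c2)c(O)c1 | intermediate (not isolated)
11 | (2E)-3-(diethylamino)-1-[4-(geranyloxy)-2-hydroxyphenyl]-3-[3,4-bis(tert-butyldimethylsilyloxy)phenyl]prop-2-en-1-one | CC(C)=CCC/C(C)=C/COc1ccc(C(=O)/C=C(/N(CC)CC)c2ccc(O[Si](C)(C)C(C)(C)C)c(O[Si](C)(C)C(C)(C)C)c2)c(O)c1 | intermediate (not isolated)
12 | 2-[3,4-bis(tert-butyldimethylsilyloxy)phenyl]-7-(geranyloxy)-4H-chromen-4-one | CC(C)=CCC/C(C)=C/COc1ccc2c(c1)OC(c1ccc(O[Si](C)(C)C(C)(C)C)c(O[Si](C)(C)C(C)(C)C)c1)=CC2=O | intermediate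
13 | (2S)-2-[3,4-bis(tert-butyldimethylsilyloxy)phenyl]-7-(geranyloxy)chroman-4-one | CC(C)=CCC/C(C)=C/COc1ccc2c(c1)O[C@H](c1ccc(O[Si](C)(C)C(C)(C)C)c(O[Si](C)(C)C(C)(C)C)c1)CC2=O | intermediate
14 | sodium (2S)-2-[3,4-bis(tert-butyldimethylsilyloxy)phenyl]-7-(geranyloxy)-2H-chromen-4-olate | CC(C)=CCC/C(C)=C/COc1ccc2c(c1)O[C@H](c1ccc(O[Si](C)(C)C(C)(C)C)c(O[Si](C)(C)C(C)(C)C)c1)C=C2[O-].[Na+] | intermediate (not isolated)
15 | (2R,3R)-2-[3,4-bis(tert-butyldimethylsilyloxy)phenyl]-7-(geranyloxy)-3-hydroxychroman-4-one | CC(C)=CCC/C(C)=C/COc1ccc2c(c1)O[C@H](c1ccc(O[Si](C)(C)C(C)(C)C)c(O[Si](C)(C)C(C)(C)C)c1)[C@@H](O)C2=O | intermediate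
16 | (2R,3R)-2-(3,4-dihydroxyphenyl)-7-(geranyloxy)-3-hydroxychroman-4-one | CC(C)=CCC/C(C)=C/COc1ccc2c(c1)O[C@H](c1ccc(O)c(O)c1)[C@@H](O)C2=O | target

## Step count and least certain steps

Total step count: 9. Longest linear sequence: 7 steps (steps 1, 2, 3, 6, 7, 8, 9).

**Step 6 (key step).** Three processes are most likely to interfere:
- CO-free alkynylation followed by five-membered closure, if CO insertion is slow at low pressure.
- Aminocarbonylation of the aroyl–palladium intermediate by the solvent amine.
- Ionisation of the allylic ether by zerovalent palladium once the aryl iodide is consumed, or loss of a silyl group to the amine on prolonged heating.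

The fallback makes the ynone without palladium or CO. It sets out from 4 and 8. Magnesium-mediated ortho-formylation of 4 (MgCl2, Et3N, paraformaldehyde, MeCN, reflux) should give 4-(geranyloxy)-2-hydroxybenzaldehyde F1. Alkyne 8 is lithiated with n-BuLi in THF at –78 °C and added in two-fold amount, the first equivalent serving to deprotonate the phenol, to give the racemic propargylic alcohol 1-[4-(geranyloxy)-2-hydroxyphenyl]-3-[3,4-bis(tert-butyldimethylsilyloxy)phenyl]prop-2-yn-1-ol F2. Oxidation with MnO2 in CH2Cl2 gives ynone 10, here isolated. Et2NH in EtOH then converts 10 through 11 into the flavone, so the fallback comes back to the route at 12.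

**Step 7.** Face discrimination may be poor because C2 carries two flat substituents of similar size (aryl and aryloxy). Over-reduction of the new ketone by excess hydride and erosion of optical purity through reversible opening of ring C at the enolate stage are the other risks. The fallback sets out from 12. Unselective 1,4-reduction with LiBH(s-Bu)3 in THF at –78 °C gives the racemic flavanone 2-[3,4-bis(tert-butyldimethylsilyloxy)phenyl]-7-(geranyloxy)chroman-4-one F3. Kinetic resolution by asymmetric transfer hydrogenation follows, using RuCl(p-cymene)[TsDPEN] in HCO2H/Et3N with the antipode of the catalyst that consumes the (2R)-ketone. That ketone is reduced to the cis-alcohol (2R,4R)-2-[3,4-bis(tert-butyldimethylsilyloxy)phenyl]-7-(geranyloxy)chroman-4-ol F4, and the unreacted ketone is separated by chromatography. The fallback comes back at 13 at the cost of half the material.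

**Step 8.** The enolate may undergo β-elimination of the O1 phenoxide (E1cB opening of ring C), which would racemise C2 or destroy the material. It may also add to the sulfonimine by-product, or be hydroxylated with incomplete trans selectivity. The fallback avoids a metal enolate and sets out from 13. Soft enolisation (Me3SiOTf, Et3N, CH2Cl2, 0 °C) gives the silyl enol ether (2S)-2-[3,4-bis(tert-butyldimethylsilyloxy)phenyl]-7-(geranyloxy)-4-(trimethylsilyloxy)-2H-chromene F5. Rubottom oxidation with one equivalent of dimethyldioxirane in acetone at –78 °C relies on the enol ether double bond being far more nucleophilic than the trisubstituted alkenes. After silyl migration it gives (2R,3R)-2-[3,4-bis(tert-butyldimethylsilyloxy)phenyl]-7-(geranyloxy)-3-(trimethylsilyloxy)chroman-4-one F6. Dilute AcOH in aqueous THF removes the trimethylsilyl group, and the fallback comes back at 15.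

**Step 3.** Iodination may occur at the wrong carbon (para to the hydroxyl or between the two oxygens), may proceed to di-iodination, or iodine may be consumed by the alkenes. The fallback introduces iodine before the geranyl chain and sets out from 1. Para-selective iodination of the free phenol (N-iodosuccinimide, catalytic TsOH, MeCN, rt) gives 5-hydroxy-2-iodophenyl benzoate F7. Alkylation with 2 (K2CO3, acetone, reflux) gives 5-(geranyloxy)-2-iodophenyl benzoate F8. Methanolysis (K2CO3, MeOH, rt) brings the fallback back at 5.

## Further compounds

F1 | step 6 | 4-(geranyloxy)-2-hydroxybenzaldehyde | CC(C)=CCC/C(C)=C/COc1ccc(C=O)c(O)c1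
F2 | step 6 | 1-[4-(geranyloxy)-2-hydroxyphenyl]-3-[3,4-bis(tert-butyldimethylsilyloxy)phenyl]prop-2-yn-1-ol (racemic) | CC(C)=CCC/C(C)=C/COc1ccc(C(O)C#Cc2ccc(O[Si](C)(C)C(C)(C)C)c(O[Si](C)(C)C(C)(C)C)c2)c(O)c1
F3 | step 7 | 2-[3,4-bis(tert-butyldimethylsilyloxy)phenyl]-7-(geranyloxy)chroman-4-one (racemic) | CC(C)=CCC/C(C)=C/COc1ccc2c(c1)OC(c1ccc(O[Si](C)(C)C(C)(C)C)c(O[Si](C)(C)C(C)(C)C)c1)CC2=O
F4 | step 7 | (2R,4R)-2-[3,4-bis(tert-butyldimethylsilyloxy)phenyl]-7-(geranyloxy)chroman-4-ol | CC(C)=CCC/C(C)=C/COc1ccc2c(c1)O[C@@H](c1ccc(O[Si](C)(C)C(C)(C)C)c(O[Si](C)(C)C(C)(C)C)c1)C[C@H]2O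
F5 | step 8 | (2S)-2-[3,4-bis(tert-butyldimethylsilyloxy)phenyl]-7-(geranyloxy)-4-(trimethylsilyloxy)-2H-chromene | CC(C)=CCC/C(C)=C/COc1ccc2c(c1)O[C@H](c1ccc(O[Si](C)(C)C(C)(C)C)c(O[Si](C)(C)C(C)(C)C)c1)C=C2O[Si](C)(C)C
F6 | step 8 | (2R,3R)-2-[3,4-bis(tert-butyldimethylsilyloxy)phenyl]-7-(geranyloxy)-3-(trimethylsilyloxy)chroman-4-one | CC(C)=CCC/C(C)=C/COc1ccc2c(c1)O[C@H](c1ccc(O[Si](C)(C)C(C)(C)C)c(O[Si](C)(C)C(C)(C)C)c1)[C@@H](O[Si](C)(C)C)C2=O
F7 | step 3 | 5-hydroxy-2-iodophenyl benzoate | O=C(Oc1cc(O)ccc1I)c1ccccc1
F8 | step 3 | 5-(geranyloxy)-2-iodophenyl benzoate | CC(C)=CCC/C(C)=C/COc1ccc(I)c(OC(=O)c2ccccc2)c1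
A1 | alternative 1 | (2R,3R)-3,7-bis(benzyloxy)-5-bromo-2-[3,4-bis(tert-butyldimethylsilyloxy)phenyl]chroman-4-one | c1ccccc1COc1cc(Br)c2c(c1)O[C@H](c1ccc(O[Si](C)(C)C(C)(C)C)c(O[Si](C)(C)C(C)(C)C)c1)[C@@H](OCc1ccccc1)C2=O
A2 | alternative 1 | 4-(benzyloxy)-2-bromo-6-(trimethylsilyl)phenyl trifluoromethanesulfonate | C[Si](C)(C)c1cc(OCc2ccccc2)cc(Br)c1OS(=O)(=O)C(F)(F)F
A3 | alternative 1 | methyl (2R,3R)-2-(benzyloxy)-3-[3,4-bis(tert-butyldimethylsilyloxy)phenyl]-3-hydroxypropanoate | O[C@H](c1ccc(O[Si](C)(C)C(C)(C)C)c(O[Si](C)(C)C(C)(C)C)c1)[C@@H](OCc1ccccc1)C(=O)OC
A4 | alternative 2 | (2R,3R)-2-[3,4-bis(tert-butyldimethylsilyloxy)phenyl]-7-(geranyloxy)-3-hydroxychroman-4-one | CC(C)=CCC/C(C)=C/COc1ccc2c(c1)O[C@H](c1ccc(O[Si](C)(C)C(C)(C)C)c(O[Si](C)(C)C(C)(C)C)c1)[C@@H](O)C2=O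
A5 | alternative 2 | 2-[3,4-bis(tert-butyldimethylsilyloxy)phenyl]-2-[2-formyl-5-(geranyloxy)phenoxy]acetaldehyde (racemic) | CC(C)=CCC/C(C)=C/COc1ccc(C=O)c(OC(C=O)c2ccc(O[Si](C)(C)C(C)(C)C)c(O[Si](C)(C)C(C)(C)C)c2)c1
A6 | alternative 3 | (2R,3S)-2-[3,4-bis(tert-butyldimethylsilyloxy)phenyl]-7-(geranyloxy)chroman-3-yl acetate | CC(C)=CCC/C(C)=C/COc1ccc2c(c1)O[C@H](c1ccc(O[Si](C)(C)C(C)(C)C)c(O[Si](C)(C)C(C)(C)C)c1)[C@@H](OC(C)=O)C2
A7 | alternative 3 | 5-(geranyloxy)-2-(hydroxymethyl)phenol | CC(C)=CCC/C(C)=C/COc1ccc(CO)c(O)c1
A8 | alternative 3 | (E)-2-[3,4-bis(tert-butyldimethylsilyloxy)phenyl]ethenyl acetate | CC(=O)O/C=C/c1ccc(O[Si](C)(C)C(C)(C)C)c(O[Si](C)(C)C(C)(C)C)c1
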